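Everything rests on cutting C6–C7 (germacranolide numbering: lactone O on C6, C7 carries C11(=C13H2)–C12=O), the bond shared by the ten-membered carbocycle and the α-methylene-γ-butyrolactone. The homoallylic array O–C6–C7–C11=C13 is the retron of a carbonyl allylation, so an open-chain C6 enal that ends in a (Z)-2-(bromomethyl)enoate (C7=C11, C13–Br) next to the C8 silyl ether is closed by Cr(II) umpolung (intramolecular Nozaki–Hiyama–Kishi allylation). One operation joins two electrophilic carbons, closes the carbocycle, sets C6 and C7 under control of C8 and, after lactonisation, delivers the bicycle. The chain is assembled from a glutamic-acid-derived lactone and Morita–Baylis–Hillman chemistry.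

Key step: step 17

Remark: locants C1–C15 are the germacranolide locants of the target (C4 bears formyl C15, C10 bears acetoxymethyl C14, C8 bears the acyloxy group); both ring alkenes are E by CIP although the ring carbons are cis across them; 2-[(4-methoxybenzyl)oxy]acetaldehyde is taken as a purchasable building block.

Step 1
Reactants: 1 2-[(4-methoxybenzyl)oxy]acetaldehyde; 2 methyl acrylate
Product: 3 methyl 3-hydroxy-4-[(4-methoxybenzyl)oxy]-2-methylidenebutanoate (racemic)
Conditions: DABCO (0.5 equiv), 2 (3 equiv), neat, rt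
Reagents that add atoms: none
Why: Morita–Baylis–Hillman reaction of an activated α-alkoxy aldehyde joins C5 to C4 and brings in C3 (methylidene) and the C15 ester; the racemic carbinol centre is erased in step 3.

Step 2
Reactants: 3 Baylis–Hillman alcohol
Product: 4 methyl 3-acetoxy-4-[(4-methoxybenzyl)oxy]-2-methylidenebutanoate (racemic)
Conditions: Ac2O, DMAP (cat.), pyridine, CH2Cl2, 0 °C to rt
Reagents that add atoms: acetic anhydride CC(=O)OC(C)=O
Why: DMAP-catalysed acetylation converts the allylic hydroxyl into the leaving group needed for allylic substitution.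

Step 3
Reactants: 4 Baylis–Hillman acetate; 5 (1,3-dioxolan-2-ylmethyl)magnesium bromide
Product: 6 methyl (2E)-2-[2-(1,3-dioxolan-2-yl)ethyl]-4-[(4-methoxybenzyl)oxy]but-2-enoate
Conditions: 5 (1.5 equiv), CuI (10 mol%), THF, −40 to 0 °C
Reagents that add atoms: none
Why: Copper-catalysed SN2′ substitution of the Baylis–Hillman acetate forms C2–C3 and moves the alkene to C4=C5 with the ester trans to the C5 substituent (least A(1,3) strain), i.e. the (E)-enoate with C3 cis to C6 as the ring requires.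

Step 4
Reactants: 6 enoate
Product: 7 (2E)-2-[2-(1,3-dioxolan-2-yl)ethyl]-4-[(4-methoxybenzyl)oxy]but-2-en-1-ol
Conditions: DIBAL-H (2.5 equiv), CH2Cl2, −78 °C; Rochelle salt
Reagents that add atoms: none
Why: DIBAL-H 1,2-reduction of the enoate gives the C15 allylic alcohol with retention of alkene geometry and leaves the dioxolane and PMB ether intact.

Step 5
Reactants: 7 allylic alcohol
Product: 8 tert-butyl{[(2E)-2-[2-(1,3-dioxolan-2-yl)ethyl]-4-[(4-methoxybenzyl)oxy]but-2-en-1-yl]oxy}dimethylsilane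
Conditions: TBSCl, imidazole, CH2Cl2, 0 °C to rt
Reagents that add atoms: tert-butyldimethylsilyl chloride CC(C)(C)[Si](C)(C)Cl
Why: Routine silylation of the primary allylic alcohol; TBS is chosen so that O15 and O8 can later be unmasked together.

Step 6
Reactants: 8 dioxolane
Product: 10 (4E)-4-{[(tert-butyldimethylsilyl)oxy]methyl}-6-[(4-methoxybenzyl)oxy]hex-4-enal, via pyridinium N,O-acetal triflate 9 (not isolated)
Conditions: TESOTf, 2,4,6-collidine, CH2Cl2, 0 °C; then H2O, rt
Reagents that add atoms: water O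
Why: Chemoselective cleavage of an aldehyde-derived 1,3-dioxolane under non-protic silyl triflate/collidine conditions (collidinium N,O-acetal, then hydrolysis) frees the C1 aldehyde while the primary allylic TBS ether and the PMB ether survive.

Step 7
Reactants: 11 (5S)-5-(hydroxymethyl)oxolan-2-one
Product: 12 (5S)-5-{[(triethylsilyl)oxy]methyl}oxolan-2-one
Conditions: TESCl, imidazole, CH2Cl2, 0 °C
Reagents that add atoms: chlorotriethylsilane CC[Si](CC)(CC)Cl
Why: Silylation of the chiral-pool lactone, which supplies C7–C10, C14 and the (S)-configured C8 whose C–O bond is never broken; TES is chosen because a primary TES ether can later be oxidised directly in the presence of TBS ethers.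

Step 8
Reactants: 12 TES lactone; 10 aldehyde
Product: 15 (3E,5S)-3-[(4E)-4-{[(tert-butyldimethylsilyl)oxy]methyl}-6-[(4-methoxybenzyl)oxy]hex-4-en-1-ylidene]-5-{[(triethylsilyl)oxy]methyl}oxolan-2-one, via β-hydroxy lactone 13 (not isolated), via mesylate 14 (not isolated)
Conditions: LDA, THF, −78 °C; 10; then MsCl, −78 to 0 °C; then DBU, rt
Reagents that add atoms: none
Why: Aldol addition of the lactone enolate (C10) to the C1 aldehyde and E1cB elimination of the mesylate give the exocyclic alkene with C2 anti to the lactone carbonyl, the (E)-alkylidene lactone favoured thermodynamically and by A(1,3) strain, which places C2 cis to C9; C8 is not touched.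

Step 9
Reactants: 15 alkylidene lactone
Product: 16 (2S,4E,8E)-8-{[(tert-butyldimethylsilyl)oxy]methyl}-4-(hydroxymethyl)-10-[(4-methoxybenzyl)oxy]-1-[(triethylsilyl)oxy]deca-4,8-dien-2-ol
Conditions: DIBAL-H (4 equiv), CH2Cl2, −78 to 0 °C; Rochelle salt
Reagents that add atoms: none
Why: DIBAL-H reduces the α-alkylidene lactone through the lactol to the primary allylic alcohol (C14) and frees the C8 hydroxyl by acyl C–O cleavage, so configuration and alkene geometry are retained.

Step 10
Reactants: 16 diol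
Product: 17 (2S,4E,8E)-4-(acetoxymethyl)-8-{[(tert-butyldimethylsilyl)oxy]methyl}-10-[(4-methoxybenzyl)oxy]-1-[(triethylsilyl)oxy]deca-4,8-dien-2-ol
Conditions: AcCl (1.05 equiv), 2,4,6-collidine, CH2Cl2, −78 °C
Reagents that add atoms: acetyl chloride CC(=O)Cl
Why: Kinetically selective acetylation of the unhindered primary allylic alcohol over the secondary C8 hydroxyl installs the C14 acetate of the target.

Step 11
Reactants: 17 hydroxy acetate
Product: 18 (2S,4E,8E)-4-(acetoxymethyl)-2-[(tert-butyldimethylsilyl)oxy]-8-{[(tert-butyldimethylsilyl)oxy]methyl}-10-[(4-methoxybenzyl)oxy]-1-[(triethylsilyl)oxy]deca-4,8-diene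
Conditions: TBSOTf, 2,6-lutidine, CH2Cl2, −78 °C
Reagents that add atoms: tert-butyldimethylsilyl triflate CC(C)(C)[Si](C)(C)OS(=O)(=O)C(F)(F)F
Why: Silyl triflate silylation of the secondary alcohol gives the bulky C8 silyl ether that later controls the key step and keeps O8 from cyclising onto C13.

Step 12
Reactants: 18 primary TES ether
Product: 19 (2S,4E,8E)-4-(acetoxymethyl)-2-[(tert-butyldimethylsilyl)oxy]-8-{[(tert-butyldimethylsilyl)oxy]methyl}-10-[(4-methoxybenzyl)oxy]deca-4,8-dienal
Conditions: (COCl)2 (4 equiv), DMSO (8 equiv), CH2Cl2, −78 to −40 °C; then Et3N, −78 to 0 °C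
Reagents that add atoms: none
Why: Swern reagent cleaves the unhindered primary O–SiEt3 bond and oxidises it in the same pot (known direct oxidation of primary TES ethers), whereas the TBS ethers are inert; low temperature protects the α-silyloxy aldehyde from epimerisation.

Step 13
Reactants: 19 aldehyde; 2 methyl acrylate
Product: 20 methyl (4S,6E,10E)-6-(acetoxymethyl)-4-[(tert-butyldimethylsilyl)oxy]-10-{[(tert-butyldimethylsilyl)oxy]methyl}-3-hydroxy-12-[(4-methoxybenzyl)oxy]-2-methylidenedodeca-6,10-dienoate (C3 epimers)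
Conditions: DABCO (1 equiv), 2 (10 equiv), neat, rt
Reagents that add atoms: none
Why: Morita–Baylis–Hillman reaction of the electrophilic α-silyloxy aldehyde installs C11, C12 and C13; the new C7 carbinol forms as an epimer mixture of no consequence because C7 becomes sp2 in step 14.

Step 14
Reactants: 20 Baylis–Hillman alcohol
Product: 21 methyl (2Z,4S,6E,10E)-6-(acetoxymethyl)-2-(bromomethyl)-4-[(tert-butyldimethylsilyl)oxy]-10-{[(tert-butyldimethylsilyl)oxy]methyl}-12-[(4-methoxybenzyl)oxy]dodeca-2,6,10-trienoate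
Conditions: NBS, Me2S, CH2Cl2, 0 °C to rt
Reagents that add atoms: N-bromosuccinimide O=C1CCC(=O)N1Br
Why: Bromodimethylsulfonium activation of the allylic alcohol (Corey–Kim-type reagent) and SN2′ attack of bromide at C13 give the rearranged primary allylic bromide as the thermodynamically preferred (Z)-2-(bromomethyl)enoate under conditions that spare silyl ethers, acetate and PMB ether.

Step 15
Reactants: 21 PMB ether
Product: 22 methyl (2Z,4S,6E,10E)-6-(acetoxymethyl)-2-(bromomethyl)-4-[(tert-butyldimethylsilyl)oxy]-10-{[(tert-butyldimethylsilyl)oxy]methyl}-12-hydroxydodeca-2,6,10-trienoate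
Conditions: DDQ, CH2Cl2/pH 7 buffer, 0 °C
Reagents that add atoms: none
Why: Oxidative PMB cleavage by DDQ (hydride abstraction, hydrolysis of the oxocarbenium ion) frees the C6 alcohol without touching the silyl ethers, the acetate or the allylic bromide.

Step 16
Reactants: 22 allylic alcohol
Product: 23 methyl (2Z,4S,6E,10E)-6-(acetoxymethyl)-2-(bromomethyl)-4-[(tert-butyldimethylsilyl)oxy]-10-{[(tert-butyldimethylsilyl)oxy]methyl}-12-oxododeca-2,6,10-trienoate
Conditions: MnO2 (excess), CH2Cl2, rt
Reagents that add atoms: none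
Why: MnO2 oxidises the allylic alcohol to the enal under neutral conditions, which keeps the C4=C5 geometry (C6 cis to C3) and the allylic bromide intact.

Step 17
Reactants: 23 bromo enal
Product: 26 (3aS,4S,6E,10E,11aR)-6-(acetoxymethyl)-4-[(tert-butyldimethylsilyl)oxy]-10-{[(tert-butyldimethylsilyl)oxy]methyl}-3-methylidene-3a,4,5,8,9,11a-hexahydrocyclodeca[b]furan-2(3H)-one, via allylchromium(III) dichloride 24 (not isolated), via hydroxy ester 25 (not isolated)
Conditions: CrCl2 (8 equiv), THF/DMF (3:1), 23 added by syringe pump (final 0.003 M), rt; aq. NH4Cl; then PPTS (cat.), benzene, 50 °C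
Reagents that add atoms: none
Why: Cr(II) reduces the allylic C13–Br bond of 23 in two one-electron steps to the η1-allylchromium(III) species 24, which turns the normally electrophilic enoate β-carbon C7 into a nucleophile that adds through a closed six-membered chair (Cr–O=C6) to the C6 aldehyde, and the hydroxy ester 25 so formed lactonises on mild acid treatment. The closest known reaction type is the intramolecular Nozaki–Hiyama–Kishi (Barbier-type) allylation of an aldehyde by a 2-(bromomethyl)acrylate, the standard α-methylene-γ-butyrolactone annulation, which is known to close ten-membered germacranolide rings at this bond. The carbocycle closes in a 10-exo-trig mode (C7 onto the exocyclic C6=O) and the lactone in a 5-exo-trig acyl substitution (O6 onto C12). C6 and C7 are set together by the chair, in which both ring arms (C5 on C6 and C8 on C7) are pseudo-equatorial, so that H6 and H7 end up anti (trans-lactone); the allylchromium species can equilibrate its C7=C11 geometry, so the least strained chair decides. The sense relative to C8 is controlled by allylic 1,3-strain, which holds H8 in the plane of the allyl unit, leaves the tether carbon C9 on the face that delivers the aldehyde and places the bulky OTBS group anti to the forming bond, which corresponds to the target configuration at C7 (CIP label S in 26 only because of the silyl ether). The step needs cyclisation over oligomerisation, secured by slow addition at high dilution, and chemoselectivity for the allylic bromide over the C14 allylic acetate and the enal, secured because Cr(II) inserts only into the activated C–Br bond and the allylchromium reagent adds 1,2 to aldehydes only.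

Step 18
Reactants: 26 bis-TBS lactone
Product: 27 (3aR,4S,6E,10E,11aR)-6-(acetoxymethyl)-4-hydroxy-10-(hydroxymethyl)-3-methylidene-3a,4,5,8,9,11a-hexahydrocyclodeca[b]furan-2(3H)-one
Conditions: HF·pyridine, pyridine, THF, 0 °C to rt
Reagents that add atoms: none
Why: Buffered HF cleaves both TBS ethers under mildly acidic conditions that tolerate the α-methylene lactone and the allylic acetate and do not promote translactonisation.

Step 19
Reactants: 27 diol
Product: 28 (3aR,4S,6E,10E,11aR)-6-(acetoxymethyl)-4-hydroxy-3-methylidene-2-oxo-2,3,3a,4,5,8,9,11a-octahydrocyclodeca[b]furan-10-carbaldehyde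
Conditions: MnO2 (excess), CH2Cl2, rt
Reagents that add atoms: none
Why: MnO2 oxidises only the primary allylic alcohol (C15) to the conjugated aldehyde, the secondary non-allylic C8 hydroxyl being inert, and the thermodynamically preferred (E)-2-alkylenal geometry is retained.

Step 20
Reactants: 29 ethyl 2-(hydroxymethyl)prop-2-enoate
Product: 30 ethyl 2-{[(tert-butyldimethylsilyl)oxy]methyl}prop-2-enoate
Conditions: TBSCl, imidazole, CH2Cl2, 0 °C to rt
Reagents that add atoms: tert-butyldimethylsilyl chloride CC(C)(C)[Si](C)(C)Cl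
Why: Routine silylation masks the side-chain hydroxyl so that the acid cannot self-esterify in step 22.

Step 21
Reactants: 30 silyl ether ester
Product: 31 2-{[(tert-butyldimethylsilyl)oxy]methyl}prop-2-enoic acid
Conditions: LiOH·H2O, THF/H2O, 0 °C to rt; then 1 M HCl to pH 4
Reagents that add atoms: lithium hydroxide [Li+].[OH-]
Why: Saponification of the unhindered ethyl ester at low temperature gives the acid while the primary TBS ether survives the brief mildly acidic work-up.

Step 22
Reactants: 28 hydroxy enal; 31 protected acid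
Product: 32 (3aR,4S,6E,10E,11aR)-6-(acetoxymethyl)-10-formyl-3-methylidene-2-oxo-2,3,3a,4,5,8,9,11a-octahydrocyclodeca[b]furan-4-yl 2-{[(tert-butyldimethylsilyl)oxy]methyl}prop-2-enoate
Conditions: DCC, DMAP, CH2Cl2, 0 °C to rt
Reagents that add atoms: none
Why: Steglich esterification acylates the C8 hydroxyl with retention of configuration, and the enal, acetate and both acrylate units are inert to carbodiimide activation.

Step 23
Reactants: 32 silyl-protected ester
Product: 33 (3aR,4S,6E,10E,11aR)-6-(acetoxymethyl)-10-formyl-3-methylidene-2-oxo-2,3,3a,4,5,8,9,11a-octahydrocyclodeca[b]furan-4-yl 2-(hydroxymethyl)prop-2-enoate (CNP0198933.2)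
Conditions: HF·pyridine, pyridine, THF, 0 °C
Reagents that add atoms: none
Why: Mild buffered fluoride cleavage of the primary TBS ether releases the hydroxymethyl acrylate without acyl migration or conjugate addition and should give the target.

Compound list
1 | 2-[(4-methoxybenzyl)oxy]acetaldehyde | COc1ccc(COCC=O)cc1 | starting material
2 | methyl acrylate | C=CC(=O)OC | starting material
3 | methyl 3-hydroxy-4-[(4-methoxybenzyl)oxy]-2-methylidenebutanoate (racemic) | COC(=O)C(=C)C(O)COCc1ccc(OC)cc1 | intermediate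
4 | methyl 3-acetoxy-4-[(4-methoxybenzyl)oxy]-2-methylidenebutanoate (racemic) | COC(=O)C(=C)C(OC(C)=O)COCc1ccc(OC)cc1 | intermediate
5 | (1,3-dioxolan-2-ylmethyl)magnesium bromide | Br[Mg]CC1OCCO1 | starting material
6 | methyl (2E)-2-[2-(1,3-dioxolan-2-yl)ethyl]-4-[(4-methoxybenzyl)oxy]but-2-enoate | COC(=O)/C(CCC1OCCO1)=C/COCc1ccc(OC)cc1 | intermediate
7 | (2E)-2-[2-(1,3-dioxolan-2-yl)ethyl]-4-[(4-methoxybenzyl)oxy]but-2-en-1-ol | OC/C(CCC1OCCO1)=C/COCc1ccc(OC)cc1 | intermediate
8 | TBS ether of 7 | CC(C)(C)[Si](C)(C)OC/C(CCC1OCCO1)=C/COCc1ccc(OC)cc1 | intermediate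
9 | 2,4,6-trimethylpyridinium N,O-acetal triflate at C1 (O-CH2CH2-OTES arm) | CC[Si](CC)(CC)OCCOC(CC/C(CO[Si](C)(C)C(C)(C)C)=C\COCc1ccc(OC)cc1)[n+]1c(C)cc(C)cc1C.[O-]S(=O)(=O)C(F)(F)F | intermediate (not isolated)
10 | (4E)-4-{[(tert-butyldimethylsilyl)oxy]methyl}-6-[(4-methoxybenzyl)oxy]hex-4-enal | O=CCC/C(CO[Si](C)(C)C(C)(C)C)=C\COCc1ccc(OC)cc1 | intermediate
11 | (5S)-5-(hydroxymethyl)oxolan-2-one | O=C1CC[C@@H](CO)O1 | starting material
12 | (5S)-5-{[(triethylsilyl)oxy]methyl}oxolan-2-one | CC[Si](CC)(CC)OC[C@@H]1CCC(=O)O1 | intermediate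
13 | β-hydroxy lactone (aldol adduct of 12 and 10, epimers at C10 and C1, 5S) | O=C1O[C@H](CO[Si](CC)(CC)CC)CC1C(O)CC/C(CO[Si](C)(C)C(C)(C)C)=C\COCc1ccc(OC)cc1 | intermediate (not isolated)
14 | mesylate of 13 | O=C1O[C@H](CO[Si](CC)(CC)CC)CC1C(OS(C)(=O)=O)CC/C(CO[Si](C)(C)C(C)(C)C)=C\COCc1ccc(OC)cc1 | intermediate (not isolated)
15 | (3E,5S)-3-[(4E)-4-{[(tert-butyldimethylsilyl)oxy]methyl}-6-[(4-methoxybenzyl)oxy]hex-4-en-1-ylidene]-5-{[(triethylsilyl)oxy]methyl}oxolan-2-one | O=C1O[C@H](CO[Si](CC)(CC)CC)C/C1=C\CC/C(CO[Si](C)(C)C(C)(C)C)=C\COCc1ccc(OC)cc1 | intermediate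
16 | (2S,4E,8E)-8-{[(tert-butyldimethylsilyl)oxy]methyl}-4-(hydroxymethyl)-10-[(4-methoxybenzyl)oxy]-1-[(triethylsilyl)oxy]deca-4,8-dien-2-ol | COc1ccc(COC/C=C(/CO[Si](C)(C)C(C)(C)C)CC/C=C(/CO)C[C@H](O)CO[Si](CC)(CC)CC)cc1 | intermediate
17 | (2S,4E,8E)-4-(acetoxymethyl)-8-{[(tert-butyldimethylsilyl)oxy]methyl}-10-[(4-methoxybenzyl)oxy]-1-[(triethylsilyl)oxy]deca-4,8-dien-2-ol | COc1ccc(COC/C=C(/CO[Si](C)(C)C(C)(C)C)CC/C=C(/COC(C)=O)C[C@H](O)CO[Si](CC)(CC)CC)cc1 | intermediate
18 | (2S,4E,8E)-4-(acetoxymethyl)-2-[(tert-butyldimethylsilyl)oxy]-8-{[(tert-butyldimethylsilyl)oxy]methyl}-10-[(4-methoxybenzyl)oxy]-1-[(triethylsilyl)oxy]deca-4,8-diene | COc1ccc(COC/C=C(/CO[Si](C)(C)C(C)(C)C)CC/C=C(/COC(C)=O)C[C@H](O[Si](C)(C)C(C)(C)C)CO[Si](CC)(CC)CC)cc1 | intermediate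
19 | (2S,4E,8E)-4-(acetoxymethyl)-2-[(tert-butyldimethylsilyl)oxy]-8-{[(tert-butyldimethylsilyl)oxy]methyl}-10-[(4-methoxybenzyl)oxy]deca-4,8-dienal | COc1ccc(COC/C=C(/CO[Si](C)(C)C(C)(C)C)CC/C=C(/COC(C)=O)C[C@H](O[Si](C)(C)C(C)(C)C)C=O)cc1 | intermediate
20 | methyl (4S,6E,10E)-6-(acetoxymethyl)-4-[(tert-butyldimethylsilyl)oxy]-10-{[(tert-butyldimethylsilyl)oxy]methyl}-3-hydroxy-12-[(4-methoxybenzyl)oxy]-2-methylidenedodeca-6,10-dienoate (C3 epimers) | COc1ccc(COC/C=C(/CO[Si](C)(C)C(C)(C)C)CC/C=C(/COC(C)=O)C[C@H](O[Si](C)(C)C(C)(C)C)C(O)C(=C)C(=O)OC)cc1 | intermediate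
21 | methyl (2Z,4S,6E,10E)-6-(acetoxymethyl)-2-(bromomethyl)-4-[(tert-butyldimethylsilyl)oxy]-10-{[(tert-butyldimethylsilyl)oxy]methyl}-12-[(4-methoxybenzyl)oxy]dodeca-2,6,10-trienoate | COc1ccc(COC/C=C(/CO[Si](C)(C)C(C)(C)C)CC/C=C(/COC(C)=O)C[C@H](O[Si](C)(C)C(C)(C)C)/C=C(\CBr)C(=O)OC)cc1 | intermediate
22 | methyl (2Z,4S,6E,10E)-6-(acetoxymethyl)-2-(bromomethyl)-4-[(tert-butyldimethylsilyl)oxy]-10-{[(tert-butyldimethylsilyl)oxy]methyl}-12-hydroxydodeca-2,6,10-trienoate | OC/C=C(/CO[Si](C)(C)C(C)(C)C)CC/C=C(/COC(C)=O)C[C@H](O[Si](C)(C)C(C)(C)C)/C=C(\CBr)C(=O)OC | intermediate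
23 | methyl (2Z,4S,6E,10E)-6-(acetoxymethyl)-2-(bromomethyl)-4-[(tert-butyldimethylsilyl)oxy]-10-{[(tert-butyldimethylsilyl)oxy]methyl}-12-oxododeca-2,6,10-trienoate | O=C/C=C(/CO[Si](C)(C)C(C)(C)C)CC/C=C(/COC(C)=O)C[C@H](O[Si](C)(C)C(C)(C)C)/C=C(\CBr)C(=O)OC | intermediate
24 | allylchromium(III) dichloride from 23 (Cr on C13, solvent ligands omitted) | O=C/C=C(/CO[Si](C)(C)C(C)(C)C)CC/C=C(/COC(C)=O)C[C@H](O[Si](C)(C)C(C)(C)C)/C=C(\C[Cr](Cl)Cl)C(=O)OC | intermediate (not isolated)
25 | methyl 2-[(1S,2R,3E,7E,10S)-8-(acetoxymethyl)-10-[(tert-butyldimethylsilyl)oxy]-4-{[(tert-butyldimethylsilyl)oxy]methyl}-2-hydroxycyclodeca-3,7-dien-1-yl]prop-2-enoate | CC(C)(C)[Si](C)(C)O[C@H]1C/C(COC(C)=O)=C\CC/C(CO[Si](C)(C)C(C)(C)C)=C\[C@@H](O)[C@@H]1C(=C)C(=O)OC | intermediate (not isolated)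
26 | (3aS,4S,6E,10E,11aR)-6-(acetoxymethyl)-4-[(tert-butyldimethylsilyl)oxy]-10-{[(tert-butyldimethylsilyl)oxy]methyl}-3-methylidene-3a,4,5,8,9,11a-hexahydrocyclodeca[b]furan-2(3H)-one | CC(C)(C)[Si](C)(C)O[C@H]1C/C(COC(C)=O)=C\CC/C(CO[Si](C)(C)C(C)(C)C)=C\[C@H]2OC(=O)C(=C)[C@H]12 | intermediate
27 | (3aR,4S,6E,10E,11aR)-6-(acetoxymethyl)-4-hydroxy-10-(hydroxymethyl)-3-methylidene-3a,4,5,8,9,11a-hexahydrocyclodeca[b]furan-2(3H)-one | O[C@H]1C/C(COC(C)=O)=C\CC/C(CO)=C\[C@H]2OC(=O)C(=C)[C@H]12 | intermediate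
28 | (3aR,4S,6E,10E,11aR)-6-(acetoxymethyl)-4-hydroxy-3-methylidene-2-oxo-2,3,3a,4,5,8,9,11a-octahydrocyclodeca[b]furan-10-carbaldehyde | O[C@H]1C/C(COC(C)=O)=C\CC/C(C=O)=C\[C@H]2OC(=O)C(=C)[C@H]12 | intermediate
29 | ethyl 2-(hydroxymethyl)prop-2-enoate | C=C(CO)C(=O)OCC | starting material
30 | ethyl 2-{[(tert-butyldimethylsilyl)oxy]methyl}prop-2-enoate | C=C(CO[Si](C)(C)C(C)(C)C)C(=O)OCC | intermediate
31 | 2-{[(tert-butyldimethylsilyl)oxy]methyl}prop-2-enoic acid | C=C(CO[Si](C)(C)C(C)(C)C)C(=O)O | intermediate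
32 | (3aR,4S,6E,10E,11aR)-6-(acetoxymethyl)-10-formyl-3-methylidene-2-oxo-2,3,3a,4,5,8,9,11a-octahydrocyclodeca[b]furan-4-yl 2-{[(tert-butyldimethylsilyl)oxy]methyl}prop-2-enoate | C=C(CO[Si](C)(C)C(C)(C)C)C(=O)O[C@H]1C/C(COC(C)=O)=C\CC/C(C=O)=C\[C@H]2OC(=O)C(=C)[C@H]12 | intermediate
33 | (3aR,4S,6E,10E,11aR)-6-(acetoxymethyl)-10-formyl-3-methylidene-2-oxo-2,3,3a,4,5,8,9,11a-octahydrocyclodeca[b]furan-4-yl 2-(hydroxymethyl)prop-2-enoate (CNP0198933.2) | C=C(CO)C(=O)O[C@H]1C/C(COC(C)=O)=C\CC/C(C=O)=C\[C@H]2OC(=O)C(=C)[C@H]12 | target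

Total step count: 23. Longest linear sequence: 20 steps (steps 1–6, 8–19, 22 and 23).

Steps most likely to fail

Step 17 (ring closure). What may go wrong is poor facial selectivity at the C6 aldehyde (closure through a chair that leads to the 6,7-syn, cis-lactone series) and competing intermolecular coupling. The fallback re-sets C6 after ring closure by a redox relay instead of relying on the allylation transition state. Setting out from 23, the Cr(II) closure is run as above but worked up without the acid treatment, so that the 6-epimeric hydroxy ester methyl 2-[(1S,2S,3E,7E,10S)-8-(acetoxymethyl)-10-[(tert-butyldimethylsilyl)oxy]-4-{[(tert-butyldimethylsilyl)oxy]methyl}-2-hydroxycyclodeca-3,7-dien-1-yl]prop-2-enoate F1 is isolated. Dess–Martin oxidation (NaHCO3, CH2Cl2, 0 °C) should give the ring enone methyl 2-[(1R,3E,7E,10S)-8-(acetoxymethyl)-10-[(tert-butyldimethylsilyl)oxy]-4-{[(tert-butyldimethylsilyl)oxy]methyl}-2-oxocyclodeca-3,7-dien-1-yl]prop-2-enoate F2. Luche reduction (NaBH4, CeCl3·7H2O, MeOH, −78 °C), in which hydride should attack the enone from its exposed peripheral face, comes back to the route at hydroxy ester 25, which is lactonised to 26 as in step 17.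

Step 13 (Baylis–Hillman reaction on the hindered α-silyloxy aldehyde). What may go wrong is a very slow amine-catalysed addition, during which the aldehyde epimerises at C8 or decomposes. The fallback replaces amine catalysis by a preformed vinylmetal: setting out from 19, [1-(methoxycarbonyl)vinyl]diisobutylaluminium (from methyl propiolate, DIBAL-H and N-methylmorpholine N-oxide in THF at 0 °C) should add to the aldehyde at −78 to 0 °C within minutes and come back to the route at 20; no new isolated compound arises (F0).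

Step 3 (copper-catalysed SN2′ substitution). What may go wrong is loss of regio- and stereocontrol with the chelated, weakly nucleophilic acetal Grignard reagent (direct SN2 or carbonyl attack, E/Z erosion). The fallback forms C2–C3 by a sigmatropic shift instead: setting out from 3, mercury(II)-acetate-catalysed transvinylation with ethyl vinyl ether (reflux) gives the allyl vinyl ether methyl 3-(ethenyloxy)-4-[(4-methoxybenzyl)oxy]-2-methylidenebutanoate F3. Its Claisen rearrangement (toluene, 110 °C) should deliver methyl (2E)-4-[(4-methoxybenzyl)oxy]-2-(3-oxopropyl)but-2-enoate F4 with the (E)-enoate geometry typical of Baylis–Hillman-derived esters, and acetalisation (ethylene glycol, PPTS, benzene, Dean–Stark) comes back to the route at 6.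

Further compounds
F1 | step 17 | methyl 2-[(1S,2S,3E,7E,10S)-8-(acetoxymethyl)-10-[(tert-butyldimethylsilyl)oxy]-4-{[(tert-butyldimethylsilyl)oxy]methyl}-2-hydroxycyclodeca-3,7-dien-1-yl]prop-2-enoate | CC(C)(C)[Si](C)(C)O[C@H]1C/C(COC(C)=O)=C\CC/C(CO[Si](C)(C)C(C)(C)C)=C\[C@H](O)[C@@H]1C(=C)C(=O)OC
F2 | step 17 | methyl 2-[(1R,3E,7E,10S)-8-(acetoxymethyl)-10-[(tert-butyldimethylsilyl)oxy]-4-{[(tert-butyldimethylsilyl)oxy]methyl}-2-oxocyclodeca-3,7-dien-1-yl]prop-2-enoate | CC(C)(C)[Si](C)(C)O[C@H]1C/C(COC(C)=O)=C\CC/C(CO[Si](C)(C)C(C)(C)C)=C\C(=O)[C@@H]1C(=C)C(=O)OC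
F0 | step 13 | none | none
F3 | step 3 | methyl 3-(ethenyloxy)-4-[(4-methoxybenzyl)oxy]-2-methylidenebutanoate | COC(=O)C(=C)C(OC=C)COCc1ccc(OC)cc1
F4 | step 3 | methyl (2E)-4-[(4-methoxybenzyl)oxy]-2-(3-oxopropyl)but-2-enoate | COC(=O)/C(CCC=O)=C/COCc1ccc(OC)cc1
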